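**Pl​an**

Numbering (clerodane): ring A = C1–C5/C10, ring B = C5–C10, C17/C18 = exocyclic CH2 on C8/C4, C19/C20 = methyls on C5/C9, C11–C16 = side chain with the lactone.
Cuts, in order: C8=C17 (α-methylenation); C4=C18 (reductive allylic transposition of a C18–O carbonate, which also frees 6-OH); the C1 ester; C1–C2 and C5–C10 together; C5–C6 (alkenylmagnesium plus aldehyde); C12–C13 (aldol); the two C9–C bonds (lactone alkylations).
Enabling feature: in ring A the O-bearing C1–C10(H) pair and the C2–C3–C4(C18)–C5(CH3) unit are an alkene and a diene already linked through C6–C9 of ring B. A C1≡C10 alkyne, once hydroborated, can therefore close rings A and B in one intramolecular Diels–Alder step, and its C–B bond becomes C1–O.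
Forward order: chiral lactone, C9 quaternary centre, alkyne and side-chain lactone, C5–C6 union with the Z-diene fragment, temporary seven-membered C18–O/C6–O carbonate ring, rings A and B together, then ester, ketone and the two exocyclic methylenes.
Stereochemistry: C7 from (R)-5-(hydroxymethyl)butanolide (helper centre, later the ketone); C9 by trans-alkylation of that lactone; C12/C13 by an oxazolidinone syn-aldol; C6 by chelation control from C7; C1/C5/C10 in the cycloaddition from the E-alkenylborane, the Z-diene and the substituted chair tether.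

Key step: step 17

Remark: 9, 11 and 14 are mixtures at one centre that is re-formed or removed in the next operation; their SMILES show the major epimer (9) or leave that centre open (11, 14).

**Route**

Step 1
Reactants: 1 but-2-yn-1-ol
Product: 3 (2Z)-2-ethenyl-3-iodobut-2-en-1-ol, via magnesium chelate 2 (not isolated)
Conditions: CH2=CHMgCl (3.5 equiv), THF/PhMe, reflux; then I2, THF, −78 → 0 °C
Reagents that add atoms: vinylmagnesium chloride, C=C[Mg]Cl; iodine, II
Why: Alkoxide-directed anti-carbomagnesiation of a propargylic alcohol puts vinyl on the carbon next to CH2O and magnesium on the far carbon, cis to CH2O in a five-membered chelate, and iodinolysis with retention should give the tetrasubstituted Z-iodide (alkene geometry from the chelate, no stereocentre).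

Step 2
Reactants: 4 (4S)-4-benzyl-1,3-oxazolidin-2-one; 5 methyl 4-chloro-4-oxobutanoate
Product: 6 methyl 4-[(4S)-4-benzyl-2-oxo-1,3-oxazolidin-3-yl]-4-oxobutanoate
Conditions: n-BuLi, THF, −78 °C; then 5, −78 → 0 °C
Reagents that add atoms: none
Why: N-Acylation of the lithiated oxazolidinone by the acid chloride should be clean because the methyl ester is far less electrophilic; no new stereocentre.

Step 3
Reactants: 7 (5R)-5-(hydroxymethyl)oxolan-2-one
Product: 8 (5R)-5-[(trityloxy)methyl]oxolan-2-one
Conditions: TrCl, Et3N, DMAP (cat.), CH2Cl2, rt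
Reagents that add atoms: trityl chloride, ClC(c1ccccc1)(c1ccccc1)c1ccccc1
Why: Tritylation of the primary alcohol installs the bulky group that later shields one face of the lactone enolate; no new stereocentre.

Step 4
Reactants: 8 trityl lactone
Product: 9 (3S,5R)-3-methyl-5-[(trityloxy)methyl]oxolan-2-one
Conditions: LiN(i-Pr)2, THF, −78 °C; then MeI
Reagents that add atoms: iodomethane, CI
Why: Lactone enolate alkylation should give mainly the trans product, and the epimer ratio does not matter because this centre is re-enolised in step 5.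

Step 5
Reactants: 9 methyl lactone
Product: 10 (3S,5R)-3-methyl-3-(prop-2-en-1-yl)-5-[(trityloxy)methyl]oxolan-2-one
Conditions: LiN(i-Pr)2, THF/DMPU, −78 °C; then allyl bromide, −78 → −40 °C
Reagents that add atoms: allyl bromide, C=CCBr
Why: The second enolate alkylation should occur anti to the trityloxymethyl group, so allyl enters trans and methyl ends cis to CH2OTr, which fixes the quaternary C9 centre (substrate-controlled lactone enolate alkylation).

Step 6
Reactants: 10 allyl methyl lactone
Product: 11 (3S,5R)-3-methyl-3-(prop-2-en-1-yl)-5-[(trityloxy)methyl]oxolan-2-ol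
Conditions: i-Bu2AlH, CH2Cl2, −78 °C; aq. KNaC4H4O6 (potassium sodium tartrate) work-up
Reagents that add atoms: none
Why: Partial reduction of the hindered lactone should stop at the lactol because the tetrahedral aluminate is stable at −78 °C.

Step 7
Reactants: 11 lactol
Product: 12 (2R,4S)-4-ethynyl-4-methyl-1-(trityloxy)hept-6-en-2-ol
Conditions: dimethyl (1-diazo-2-oxopropyl)phosphonate, K2CO3, MeOH, 0 °C → rt
Reagents that add atoms: dimethyl (1-diazo-2-oxopropyl)phosphonate, CC(=O)C(=[N+]=[N-])P(=O)(OC)OC
Why: Ohira–Bestmann (Seyferth–Gilbert) homologation of the lactol through its ring-opened hydroxy-aldehyde tautomer should give the terminal alkyne and free the C7 hydroxyl; the quaternary α-carbon cannot epimerise.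

Step 8
Reactants: 12 alkynol
Product: 13 PMB ether of 12
Conditions: NaH, PMBCl, Bu4NI (cat.), THF/DMF, 0 °C → rt
Reagents that add atoms: 4-methoxybenzyl chloride, COc1ccc(CCl)cc1
Why: Williamson etherification of the secondary alkoxide gives the ether that later serves as the chelating group; NaH deprotonates the alcohol in preference to the alkyne.

Step 9
Reactants: 13 PMB ether
Product: 15 (3R,5R)-3-ethynyl-5-[(4-methoxybenzyl)oxy]-3-methyl-6-(trityloxy)hexanal, via vicinal diol 14 (not isolated)
Conditions: OsO4 (2 mol %), NaIO4, 2,6-lutidine, dioxane/H2O, rt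
Reagents that add atoms: osmium tetroxide, O=[Os](=O)(=O)=O; sodium periodate, [Na+].[O-]I(=O)(=O)=O
Why: Lemieux–Johnson oxidation (dihydroxylation, then periodate cleavage) should cleave the monosubstituted alkene while the alkyne, which is dihydroxylated far more slowly, survives.

Step 10
Reactants: 15 aldehyde; 6 succinate imide
Product: 16 syn-aldol adduct (12R,13S)
Conditions: 6, Bu2BOTf, i-Pr2NEt, CH2Cl2, −78 → 0 °C; then 15, −78 → 0 °C; pH 7 buffer, MeOH, H2O2
Reagents that add atoms: none
Why: Evans syn-aldol reaction of the Z-boron enolate, formed at the imide α-CH2 and not at the ester, through a closed chair transition state should set C12 and C13 under control of the (S)-benzyl oxazolidinone with the target configuration at both centres.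

Step 11
Reactants: 16 aldol adduct
Product: 17 C12 tiglate of 16
Conditions: (E)-2-methylbut-2-enoyl chloride, pyridine, DMAP (cat.), CH2Cl2, 0 °C → rt
Reagents that add atoms: (E)-2-methylbut-2-enoyl chloride, C/C=C(\C)C(Cl)=O
Why: Acylation of the secondary alcohol under nucleophilic catalysis installs the final tiglate early and blocks the C12 oxygen from the later lactonisation.

Step 12
Reactants: 17 tiglate imide
Product: 19 trityl-protected alkynyl butanolide, via hydroxy ester 18 (not isolated)
Conditions: NaBH4, THF/H2O, 0 °C → rt; then PPTS (cat.), PhMe, 50 °C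
Reagents that add atoms: none
Why: NaBH4 in aqueous THF reduces the N-acyl oxazolidinone to the primary alcohol with release of the auxiliary while the methyl ester and tiglate survive, and the C16 alcohol then closes the five-membered lactone onto the methyl ester (reductive auxiliary removal, then lactonisation).

Step 13
Reactants: 19 trityl ether
Product: 20 primary alcohol (6-OH)
Conditions: TsOH·H2O (cat.), MeOH/CH2Cl2, 0 °C → rt
Reagents that add atoms: none
Why: Acid-catalysed methanolysis should remove the trityl ether selectively because the PMB ether, lactone and tiglate are stable to catalytic TsOH at room temperature.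

Step 14
Reactants: 20 primary alcohol
Product: 21 α-(PMB-oxy) aldehyde
Conditions: Dess–Martin periodinane, NaHCO3, CH2Cl2, 0 °C → rt
Reagents that add atoms: none
Why: Buffered Dess–Martin oxidation should give the α-alkoxy aldehyde without epimerisation at C7.

Step 15
Reactants: 21 aldehyde; 3 (2Z)-2-ethenyl-3-iodobut-2-en-1-ol
Product: 23 (6R,7R)-Z-dienediol, via bis(chloromagnesium) reagent 22 (not isolated)
Conditions: 3 (2.5 equiv), i-PrMgCl·LiCl (2 equiv per 3), THF, −20 → 0 °C; then 21 + MgBr2·OEt2, CH2Cl2, −78 °C; aq. NH4Cl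
Reagents that add atoms: none
Why: The first equivalent of i-PrMgCl deprotonates the alcohol of 3 and the second exchanges iodine for magnesium with retention of the alkene geometry to give the chloromagnesium alkoxide/alkenylmagnesium chloride 22, which should add to the aldehyde held in a five-membered MgBr2 chelate with the α-OPMB group from the face opposite C8, so that C6 is set syn to C7 (chelation-controlled 1,2-addition), the aldehyde reacting far faster than the lactone and ester carbonyls at −78 °C.

Step 16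
Reactants: 23 dienediol
Product: 24 seven-membered cyclic carbonate (cycloaddition precursor)
Conditions: CDI, DMAP (cat.), CH2Cl2 (high dilution), 0 °C → rt
Reagents that add atoms: 1,1'-carbonyldiimidazole, O=C(n1ccnc1)n1ccnc1
Why: CDI acylates the primary allylic alcohol and the Z geometry lets the C6 hydroxyl close the seven-membered carbonate, a temporary ring that masks both hydroxyls and later serves as the allylic leaving group.

Step 17
Reactants: 24 cyclic carbonate dienyne
Product: 27 tricyclic decalinol, via alkenylborane 25 (not isolated), via cycloadduct borane 26 (not isolated)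
Conditions: Cy2BH (1.1 equiv), THF, 0 °C → rt; then PhMe, 80 °C; then Me3NO·2H2O (3.3 equiv), 60 °C
Reagents that add atoms: trimethylamine N-oxide, C[N+](C)(C)[O-]
Why: Proposed new method: Cy2BH should add syn and anti-Markovnikov to the terminal alkyne of 24 to give the (E)-alkenylborane 25, whose empty boron p orbital lowers the alkene LUMO so that it undergoes a concerted suprafacial [4+2] cycloaddition with the tethered diene, forming C1–C2 and C5–C10 together (borane 26), after which Me3NO replaces boron by oxygen with retention. The closest known reaction types are the intermolecular Diels–Alder reaction of vinyl- and (E)-alkenyl-dialkylboranes with 1,3-dienes followed by oxidation, and the thermal type 1 intramolecular Diels–Alder reaction of 1,7,9-decatrienes; their union on a hydroborated dienyne is the untested part, argued from the matched polarity (electrophilic C10 meets the more substituted diene terminus C5) and the four-atom tether. Ring B closes as the fused ring of the type 1 mode through a chair-like C6–C9 tether lying exo to the diene while boron lies endo, which gives the trans fusion, and ring A is the cyclohexene of the cycloaddition itself with its alkene left at C3=C4. C1 and C10 are fixed relative to each other by the E geometry of 25 and C1–O by the stereoretentive oxidation; C5 is fixed by the Z-diene geometry from step 1 (C19 inside, tether outside) together with the endo mode; the diene face is fixed by the preset C6, C7 and C9 centres, because only one chair keeps C6–O, C7–OPMB and C11 equatorial with C20 axial. The step needs chemoselective hydroboration (dialkylboranes react with a terminal alkyne faster than with a conjugated diene or a trisubstituted enoate, and the carbonate masks both hydroxyls), endo selectivity (boron–diene secondary overlap plus the preferred anti tether) and facial selectivity (the three tether stereocentres).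

Step 18
Reactants: 27 decalinol
Product: 28 C1 isobutyrate
Conditions: (i-PrCO)2O, Et3N, DMAP, CH2Cl2, rt
Reagents that add atoms: isobutyric anhydride, CC(C)C(=O)OC(=O)C(C)C
Why: DMAP-catalysed acylation of the equatorial C1 alcohol with the anhydride should give the isobutyrate without touching the other esters or the carbonate.

Step 19
Reactants: 28 isobutyrate
Product: 29 C7 alcohol
Conditions: DDQ, CH2Cl2/pH 7 buffer, 0 °C → rt
Reagents that add atoms: none
Why: Oxidative cleavage of the PMB ether by DDQ (single-electron oxidation of the electron-rich arene, then hydrolysis of the oxocarbenium ion) should free the C7 alcohol under neutral conditions.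

Step 20
Reactants: 29 C7 alcohol
Product: 30 C7 ketone
Conditions: Dess–Martin periodinane, NaHCO3, CH2Cl2, rt
Reagents that add atoms: none
Why: Dess–Martin oxidation converts the C7 alcohol into the ketone and so removes the helper stereocentre, the buffered conditions leaving C6 untouched.

Step 21
Reactants: 30 keto carbonate
Product: 31 6-hydroxy-7-keto-4(18)-ene
Conditions: Pd2(dba)3·CHCl3 (5 mol %), PBu3 (20 mol %), HCO2H, Et3N, THF, 40 °C
Reagents that add atoms: none
Why: Zerovalent palladium ionises the allylic C18–O bond of the cyclic carbonate, decarboxylation frees the C6 alkoxide, and hydride from formate is delivered from palladium to the more substituted allyl terminus C3, which should give the exocyclic C4=C18 methylene and the free 6-hydroxyl in one step (Tsuji-type formate hydrogenolysis of an allylic carbonate).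

Step 22
Reactants: 31 hydroxy ketone
Product: 32 CNP0148909.1 (target)
Conditions: (CH2O)n, i-Pr2NH·CF3CO2H, THF, 65 °C
Reagents that add atoms: formaldehyde (from paraformaldehyde), C=O
Why: Amine-salt-mediated Mannich/aldol condensation with formaldehyde at C8, the only α-carbon of the ketone that carries two hydrogens, followed by elimination should give the α-methylene ketone under conditions that the esters, the lactone and the free 6-hydroxyl tolerate.

**Compound list**

1 | but-2-yn-1-ol | CC#CCO | starting material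
2 | 4-ethenyl-3-methyl-2,5-dihydro-1,2-oxamagnesole (chelated alkenylmagnesium alkoxide; salts and solvent omitted) | C=CC1=C(C)[Mg]OC1 | intermediate (not isolated)
3 | (2Z)-2-ethenyl-3-iodobut-2-en-1-ol | OC/C(C=C)=C(\I)C | intermediate
4 | (4S)-4-benzyl-1,3-oxazolidin-2-one | O=C1N[C@@H](Cc2ccccc2)CO1 | starting material
5 | methyl 4-chloro-4-oxobutanoate | COC(=O)CCC(Cl)=O | starting material
6 | methyl 4-[(4S)-4-benzyl-2-oxo-1,3-oxazolidin-3-yl]-4-oxobutanoate | COC(=O)CCC(=O)N1[C@@H](Cc2ccccc2)COC1=O | intermediate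
7 | (5R)-5-(hydroxymethyl)oxolan-2-one | OC[C@H]1CCC(=O)O1 | starting material
8 | (5R)-5-[(trityloxy)methyl]oxolan-2-one | O=C1CC[C@H](COC(c2ccccc2)(c2ccccc2)c2ccccc2)O1 | intermediate
9 | (3S,5R)-3-methyl-5-[(trityloxy)methyl]oxolan-2-one (major, trans) | O=C1O[C@@H](COC(c2ccccc2)(c2ccccc2)c2ccccc2)C[C@@H]1C | intermediate
10 | (3S,5R)-3-methyl-3-(prop-2-en-1-yl)-5-[(trityloxy)methyl]oxolan-2-one | O=C1O[C@@H](COC(c2ccccc2)(c2ccccc2)c2ccccc2)C[C@]1(C)CC=C | intermediate
11 | (3S,5R)-3-methyl-3-(prop-2-en-1-yl)-5-[(trityloxy)methyl]oxolan-2-ol (both anomers) | OC1O[C@@H](COC(c2ccccc2)(c2ccccc2)c2ccccc2)C[C@]1(C)CC=C | intermediate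
12 | (2R,4S)-4-ethynyl-4-methyl-1-(trityloxy)hept-6-en-2-ol | C#C[C@](C)(C[C@@H](O)COC(c1ccccc1)(c1ccccc1)c1ccccc1)CC=C | intermediate
13 | 1-({[(2R,4S)-4-ethynyl-4-methyl-1-(trityloxy)hept-6-en-2-yl]oxy}methyl)-4-methoxybenzene | C#C[C@](C)(C[C@@H](OCc1ccc(OC)cc1)COC(c1ccccc1)(c1ccccc1)c1ccccc1)CC=C | intermediate
14 | (4S,6R)-4-ethynyl-6-[(4-methoxybenzyl)oxy]-4-methyl-7-(trityloxy)heptane-1,2-diol (both C2 epimers) | C#C[C@](C)(C[C@@H](OCc1ccc(OC)cc1)COC(c1ccccc1)(c1ccccc1)c1ccccc1)CC(O)CO | intermediate (not isolated)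
15 | (3R,5R)-3-ethynyl-5-[(4-methoxybenzyl)oxy]-3-methyl-6-(trityloxy)hexanal | C#C[C@](C)(C[C@@H](OCc1ccc(OC)cc1)COC(c1ccccc1)(c1ccccc1)c1ccccc1)CC=O | intermediate
16 | methyl (3S,4R,6S,8R)-3-{[(4S)-4-benzyl-2-oxo-1,3-oxazolidin-3-yl]carbonyl}-6-ethynyl-4-hydroxy-8-[(4-methoxybenzyl)oxy]-6-methyl-9-(trityloxy)nonanoate (syn-aldol adduct) | C#C[C@](C)(C[C@@H](OCc1ccc(OC)cc1)COC(c1ccccc1)(c1ccccc1)c1ccccc1)C[C@@H](O)[C@H](CC(=O)OC)C(=O)N1[C@@H](Cc2ccccc2)COC1=O | intermediate
17 | 4-O-[(2E)-2-methylbut-2-enoyl] derivative (C12 tiglate) of 16 | C#C[C@](C)(C[C@@H](OCc1ccc(OC)cc1)COC(c1ccccc1)(c1ccccc1)c1ccccc1)C[C@@H](OC(=O)/C(C)=C/C)[C@H](CC(=O)OC)C(=O)N1[C@@H](Cc2ccccc2)COC1=O | intermediate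
18 | methyl (3R,4R,6S,8R)-6-ethynyl-3-(hydroxymethyl)-8-[(4-methoxybenzyl)oxy]-6-methyl-4-{[(2E)-2-methylbut-2-enoyl]oxy}-9-(trityloxy)nonanoate | C#C[C@](C)(C[C@@H](OCc1ccc(OC)cc1)COC(c1ccccc1)(c1ccccc1)c1ccccc1)C[C@@H](OC(=O)/C(C)=C/C)[C@H](CC(=O)OC)CO | intermediate (not isolated)
19 | (1R,3S,5R)-3-ethynyl-5-[(4-methoxybenzyl)oxy]-3-methyl-1-[(3R)-5-oxooxolan-3-yl]-6-(trityloxy)hexyl (2E)-2-methylbut-2-enoate | C#C[C@](C)(C[C@@H](OCc1ccc(OC)cc1)COC(c1ccccc1)(c1ccccc1)c1ccccc1)C[C@@H](OC(=O)/C(C)=C/C)[C@H]1COC(=O)C1 | intermediate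
20 | (1R,3S,5R)-3-ethynyl-6-hydroxy-5-[(4-methoxybenzyl)oxy]-3-methyl-1-[(3R)-5-oxooxolan-3-yl]hexyl (2E)-2-methylbut-2-enoate | C#C[C@](C)(C[C@@H](OCc1ccc(OC)cc1)CO)C[C@@H](OC(=O)/C(C)=C/C)[C@H]1COC(=O)C1 | intermediate
21 | (1R,3S,5R)-3-ethynyl-5-[(4-methoxybenzyl)oxy]-3-methyl-6-oxo-1-[(3R)-5-oxooxolan-3-yl]hexyl (2E)-2-methylbut-2-enoate | C#C[C@](C)(C[C@@H](OCc1ccc(OC)cc1)C=O)C[C@@H](OC(=O)/C(C)=C/C)[C@H]1COC(=O)C1 | intermediate
22 | chloromagnesium (2Z)-3-(chloromagnesio)-2-ethenylbut-2-en-1-olate (chloromagnesium alkoxide of the alkenylmagnesium chloride; LiCl and solvent omitted) | Cl[Mg]OC/C(C=C)=C(\[Mg]Cl)C | intermediate (not isolated)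
23 | (1R,3S,5R,6R,7Z)-3-ethynyl-6-hydroxy-8-(hydroxymethyl)-5-[(4-methoxybenzyl)oxy]-3,7-dimethyl-1-[(3R)-5-oxooxolan-3-yl]deca-7,9-dien-1-yl (2E)-2-methylbut-2-enoate | C#C[C@](C)(C[C@@H](OCc1ccc(OC)cc1)[C@H](O)/C(C)=C(\CO)C=C)C[C@@H](OC(=O)/C(C)=C/C)[C@H]1COC(=O)C1 | intermediate
24 | (1R,3S,5R)-5-[(4R)-6-ethenyl-5-methyl-2-oxo-4,7-dihydro-1,3-dioxepin-4-yl]-3-ethynyl-5-[(4-methoxybenzyl)oxy]-3-methyl-1-[(3R)-5-oxooxolan-3-yl]pentyl (2E)-2-methylbut-2-enoate | C#C[C@](C)(C[C@@H](OCc1ccc(OC)cc1)[C@@H]1OC(=O)OCC(C=C)=C1C)C[C@@H](OC(=O)/C(C)=C/C)[C@H]1COC(=O)C1 | intermediate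
25 | (E)-alkenyl(dicyclohexyl)borane from 24 (Cy2B on C1, E C1=C10) | C1CCCCC1B(C1CCCCC1)/C=C/[C@](C)(C[C@@H](OCc1ccc(OC)cc1)[C@@H]1OC(=O)OCC(C=C)=C1C)C[C@@H](OC(=O)/C(C)=C/C)[C@H]1COC(=O)C1 | intermediate (not isolated)
26 | 1-(dicyclohexylboryl) cycloadduct (trans-decalin, C3=C4, 6,18-cyclic carbonate) | O=C1OCC2=CC[C@@H](B(C4CCCCC4)C4CCCCC4)[C@H]3[C@@]2(C)[C@@H](O1)[C@H](OCc2ccc(OC)cc2)C[C@]3(C)C[C@@H](OC(=O)/C(C)=C/C)[C@H]1COC(=O)C1 | intermediate (not isolated)
27 | (1R,5R,6R,7R,9S,10R,12R,13R)-1-hydroxy-7-[(4-methoxybenzyl)oxy]-12-(tigloyloxy)-17-norclerod-3-en-15,16-olide 6,18-cyclic carbonate | O=C1OCC2=CC[C@@H](O)[C@H]3[C@@]2(C)[C@@H](O1)[C@H](OCc2ccc(OC)cc2)C[C@]3(C)C[C@@H](OC(=O)/C(C)=C/C)[C@H]1COC(=O)C1 | intermediate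
28 | 1-O-isobutyryl derivative of 27 | O=C1OCC2=CC[C@@H](OC(=O)C(C)C)[C@H]3[C@@]2(C)[C@@H](O1)[C@H](OCc2ccc(OC)cc2)C[C@]3(C)C[C@@H](OC(=O)/C(C)=C/C)[C@H]1COC(=O)C1 | intermediate
29 | (1R,5R,6R,7R,9R,10R,12R,13R)-7-hydroxy-1-(isobutyryloxy)-12-(tigloyloxy)-17-norclerod-3-en-15,16-olide 6,18-cyclic carbonate | O=C1OCC2=CC[C@@H](OC(=O)C(C)C)[C@H]3[C@@]2(C)[C@@H](O1)[C@H](O)C[C@]3(C)C[C@@H](OC(=O)/C(C)=C/C)[C@H]1COC(=O)C1 | intermediate
30 | (1R,5R,6R,9S,10R,12R,13R)-1-(isobutyryloxy)-7-oxo-12-(tigloyloxy)-17-norclerod-3-en-15,16-olide 6,18-cyclic carbonate | O=C1OCC2=CC[C@@H](OC(=O)C(C)C)[C@H]3[C@@]2(C)[C@@H](O1)C(=O)C[C@]3(C)C[C@@H](OC(=O)/C(C)=C/C)[C@H]1COC(=O)C1 | intermediate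
31 | (1R,5R,6R,9S,10R,12R,13R)-6-hydroxy-1-(isobutyryloxy)-7-oxo-12-(tigloyloxy)-17-norclerod-4(18)-en-15,16-olide | C=C1CC[C@@H](OC(=O)C(C)C)[C@H]2[C@@]1(C)[C@@H](O)C(=O)C[C@]2(C)C[C@@H](OC(=O)/C(C)=C/C)[C@H]1COC(=O)C1 | intermediate
32 | CNP0148909.1: (1R,5R,6R,9R,10R,12R,13R)-6-hydroxy-1-(isobutyryloxy)-7-oxo-12-(tigloyloxy)cleroda-4(18),8(17)-dien-15,16-olide | C=C1CC[C@@H](OC(=O)C(C)C)[C@H]2[C@@]1(C)[C@@H](O)C(=O)C(=C)[C@]2(C)C[C@@H](OC(=O)/C(C)=C/C)[C@H]1COC(=O)C1 | target

**Summary**

Total step count: 22. Longest linear sequence: 20 steps (steps 3–22, from 7).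

Steps most likely to fail:

Step 17 (the labelled step). What may go wrong: hydroboration of the diene vinyl group in competition with the alkyne; a cycloaddition too slow at the congested C5 terminus, so that a thermal [1,5]-hydrogen shift of the Z-methyl diene intervenes; loss of endo selectivity. The fallback uses known chemistry, with a carbonyl-activated dienophile and a Baeyer–Villiger oxidation in place of the borane. Setting out from 24, hydrozirconation with Cp2Zr(H)Cl and CuBr·SMe2-catalysed acylation with acetyl chloride should give the (E)-methyl enone F1. Me2AlCl in CH2Cl2 at −78 → −20 °C should promote the endo intramolecular Diels–Alder reaction to the 1-acetyl decalin F2. Baeyer–Villiger oxidation with bis(trimethylsilyl) peroxide and SnCl4, which spares C=C bonds and proceeds with retention, should give the C1 acetate F3. K2CO3 in MeOH cleaves the acetate and the cyclic carbonate to the triol F4 (PPTS re-closes any opened lactone), and one equivalent of CDI re-forms the seven-membered carbonate across the cis-disposed C18 and C6 hydroxyls, which comes back to the route at 27.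

Step 22. What may go wrong: slow enolisation towards the hindered C8, enediol isomerisation of the α-ketol, or conjugate addition to the product enone. Setting out from 31, Me3SiOTf/Et3N should give the bis(trimethylsilyl) compound F5 (6-O-silyl ether and C7=C8 silyl enol ether). Eschenmoser's salt then gives, after aqueous work-up, the Mannich base F6, and quaternisation with MeI followed by elimination on NaHCO3 comes back to the route at 32.

Step 15. What may go wrong: incomplete chelation control and hence poor facial selectivity at C6, deprotonation of the terminal alkyne, or attack of the organomagnesium reagent on the lactone and ester carbonyls. Setting out from 21 and 3, a Nozaki–Hiyama–Kishi coupling (CrCl2, NiCl2 as catalyst, a chiral sulfonamide–oxazoline ligand, THF) forms the same C5–C6 bond under catalyst control and tolerates the esters and the alkyne; it comes back to the route at 23 and makes no new compound (F0).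

Further compounds
F1 | step 17 | (E)-methyl enone from 24 (CH3CO on C1, E C1=C10) | CC(=O)/C=C/[C@](C)(C[C@@H](OCc1ccc(OC)cc1)[C@@H]1OC(=O)OCC(C=C)=C1C)C[C@@H](OC(=O)/C(C)=C/C)[C@H]1COC(=O)C1
F2 | step 17 | 1-acetyl analogue of 27 (acetyl in place of 1-OH) | O=C1OCC2=CC[C@@H](C(C)=O)[C@H]3[C@@]2(C)[C@@H](O1)[C@H](OCc2ccc(OC)cc2)C[C@]3(C)C[C@@H](OC(=O)/C(C)=C/C)[C@H]1COC(=O)C1
F3 | step 17 | 1-O-acetyl derivative of 27 | O=C1OCC2=CC[C@@H](OC(C)=O)[C@H]3[C@@]2(C)[C@@H](O1)[C@H](OCc2ccc(OC)cc2)C[C@]3(C)C[C@@H](OC(=O)/C(C)=C/C)[C@H]1COC(=O)C1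
F4 | step 17 | 1,6,18-triol (27 without the carbonate bridge) | OCC1=CC[C@@H](O)[C@H]2[C@@]1(C)[C@@H](O)[C@H](OCc1ccc(OC)cc1)C[C@]2(C)C[C@@H](OC(=O)/C(C)=C/C)[C@H]1COC(=O)C1
F5 | step 22 | 6-O-trimethylsilyl C7=C8 trimethylsilyl enol ether of 31 | C=C1CC[C@@H](OC(=O)C(C)C)[C@H]2[C@@]1(C)[C@@H](O[Si](C)(C)C)C(O[Si](C)(C)C)=C[C@]2(C)C[C@@H](OC(=O)/C(C)=C/C)[C@H]1COC(=O)C1
F6 | step 22 | 8-[(dimethylamino)methyl] derivative of 31 (Mannich base, both C8 epimers) | C=C1CC[C@@H](OC(=O)C(C)C)[C@H]2[C@@]1(C)[C@@H](O)C(=O)C(CN(C)C)[C@]2(C)C[C@@H](OC(=O)/C(C)=C/C)[C@H]1COC(=O)C1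
F0 | step 15 | none | none
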